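Readings and results were generated by integration for an exercise.

Litres per mole are the unit of the number I want from the earlier runs, because with it I can rank flasks that differ in how they are fed.

| flask | substrate | reagent | remark | time |
|---|---|---|---|---|
| Sunday's | 0.020 M | 0.022 M | run made earlier |  |
| Tuesday's | 0.020 M | 0.031 M | run made earlier |  |
| Friday's | 0.020 M | 0.048 M | run made earlier |  |
| Saturday's | 0.010 M | 0.022 M | run made earlier |  |
| delta | 0.020 M (fed, over 2.0 h) | 0.0220 M | all else is in the flask from the start; the feed brings no volume worth counting | 3.0 h |
| zeta | 0.020 M | 0.0220 M (fed, over 12 min) | all else is in the flask from the start; the feed brings no volume worth counting | 3.0 h |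
| theta | 0.020 M | 0.0220 M (fed, over 2.0 h) | all else is in the flask from the start; the feed brings no volume worth counting | 3.0 h |
| eta | 0.020 M | 0.0220 M | everything together at the start | 3.0 h |

| run | time / h | target / % | side product / % |
|---|---|---|---|
| Sunday's | 0.250 | 7 | 30 |
| Sunday's | 0.333 | 1 | 25 |
| Sunday's | 0.500 | 4 | 28 |
| Sunday's | 0.833 | 2 | 30 |
| Sunday's | 1.33 | 1 | 32 |
| Sunday's | 2.00 | 0 | 31 |
| Sunday's | 3.00 | 0 | 30 |
| Tuesday's | 0.250 | 4 | 38 |
| Tuesday's | 0.417 | 6 | 41 |
| Tuesday's | 0.667 | 5 | 40 |
| Tuesday's | 1.00 | 1 | 41 |
| Tuesday's | 1.50 | 0 | 45 |
| Tuesday's | 2.50 | 0 | 42 |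
| Tuesday's | 4.00 | 4 | 44 |
| Friday's | 0.500 | 3 | 56 |
| Friday's | 1.00 | 1 | 56 |
| Friday's | 1.50 | 1 | 58 |
| Friday's | 2.00 | 1 | 58 |
| Friday's | 2.50 | 2 | 60 |
| Friday's | 3.00 | 1 | 59 |
| Friday's | 4.00 | 2 | 59 |
| Saturday's | 0.667 | 1 | 39 |
| Saturday's | 1.33 | 3 | 41 |
| Saturday's | 2.00 | 1 | 38 |
| Saturday's | 3.00 | 1 | 39 |
| Saturday's | 4.00 | 1 | 44 |

(scatter of a reading: 2 percentage points)

- steps thought possible: substrate + 2 reagent -> side product; substrate + reagent <-> target; target -> over-reaction product; 2 reagent -> self-condensation product

1. which flask leads in share of target in target plus side product ("all alike" within 1.5 percentage points) (delta / zeta / theta / eta / all alike)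
2. share of target in target plus side product at the end, delta
3. share of target in target plus side product at the end, zeta
4. share of target in target plus side product at the end, theta
5. share of target in target plus side product at the end, eta

The fastest rung is reagent's working time. In Sunday's run the side product reads 30% at 0.250 h, 25% at 0.333 h, 28% at 0.500 h and 30% at 3.00 h, so with a scatter of 2 percentage points the early readings already stand near the final level, though they cannot say when its formation ends, and target ends within the scatter. Both reagent-consuming steps on the card take two reagent, so reagent squared cancels from their ratio, and side product forms per self-condensation product in proportion to substrate. Integrating with target neglected gives: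

ln(substrate charged / substrate left) = selectivity factor × self-condensation product

self-condensation product = 0.5 × reagent charged − side product

Sunday's run reads 71.3 L mol⁻¹, the selectivity factor, meaning side-product rate over self-condensation rate per mole per litre of substrate. Friday's run reads 73.1 L mol⁻¹ and Saturday's 69.6 L mol⁻¹.

The next rung is the reagent feeds, 12 min in zeta and 2.0 h in theta. They change the reagent level, but reagent is absent from the ratio, so I reckon both flasks at the side product of eta, which is Sunday's recipe.

The slowest rung is delta's substrate feed, far longer than reagent's working time. Taking 0.250 h, the time of Sunday's first reading, as a rough working time of reagent in delta, I put mean substrate over that time at 0.00125 M, so: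

side product, delta = selectivity factor × mean substrate × 0.5 × reagent charged = 4.90% of the charge

With equal traces of target, I put delta ahead of eta by a factor of 6.12.

The forecast differs: theta leads, with delta 1%, zeta 1.5%, theta 10% and eta 1%, on the ground “Theta starves the reagent, so side product falls”.

The flasks give delta in the lead: delta 8.10%, zeta 1.30%, theta 2.80%, eta 1.24%.

    substrate + 2 reagent → side product (k = 6.30 L² mol⁻² s⁻¹)
    substrate + reagent ⇌ target (K = 16.0 L mol⁻¹, k = 0.240 L mol⁻¹ s⁻¹)
    target → over-reaction product (k = 1.70 × 10⁻⁶ s⁻¹)
    2 reagent → self-condensation product (k = 0.0710 L mol⁻¹ s⁻¹)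

Side product ends at 30.8% in theta and 30.9% in eta, but at 5.90% in delta, against my 4.90%. Self-condensation carries part of delta's lead: without that step the gap to eta falls from 6.9 points to 0.74 points. The neighbour of eta charged with 0.055 M of reagent ends at 64.6% side product. From that balance, 71.3 L mol⁻¹ puts substrate left at 35.3%, and that flask holds 35.1%.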